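Cathafuran C is disconnected at C6–C1′ (prenyl), C4a–C4 and O1–C2 (pyran ring). The key step exploits the resorcinol pattern of the benzene ring: each five-carbon unit sits ortho to a ring oxygen (C6 to C7–OH, C4a to C8a–O1), both flank the C5 benzofuranyl group, and C8 between the oxygens bears only H. Heating a 4-aryl-2,6-dialkoxybenzoate that carries a 1,1-dimethylallyl ether on one oxygen, a 1,1-dimethylpropargyl ether on the other and a methyl ester on the carbon between them delivers the prenyl group and the 2,2-dimethylpyran in one operation. The benzofuranol travels as a TIPS ether, so silyl group, ester and CO2 leave together in hot alkali without acid.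

Key step: step 8

Remark: the target has no stereocentre and no stereogenic double bond, so it is achiral and no stereocontrol is needed; benzofuran-6-ol and 3-chloro-3-methylbut-1-yne are taken as purchased.

Step 1
Reactants: 1 benzofuran-6-ol
Product: 2 6-(triisopropylsilyloxy)benzofuran
Conditions: TIPSCl, imidazole, DMF, rt
Reagents that add atoms: chlorotriisopropylsilane, CC(C)[Si](Cl)(C(C)C)C(C)C
Why: Standard O-silylation of a phenol; the TIPS ether should survive n-BuLi, aqueous phosphate, DBU and heat, yet fall to hot alkali in the last step, so that no acid is ever applied to the o-prenylphenol and the chromene.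

Step 2
Reactants: 2 6-(triisopropylsilyloxy)benzofuran
Product: 4 4,4,5,5-tetramethyl-2-[6-(triisopropylsilyloxy)benzofuran-2-yl]-1,3,2-dioxaborolane, via [6-(triisopropylsilyloxy)benzofuran-2-yl]lithium 3 (not isolated)
Conditions: n-BuLi, THF, −78 °C; iPrOBpin, −78 °C → rt; aq NH4Cl
Reagents that add atoms: 2-isopropoxy-4,4,5,5-tetramethyl-1,3,2-dioxaborolane, CC(C)OB1OC(C)(C)C(C)(C)O1
Why: Lithiation–borylation; C2–H is the most acidic C–H of a benzofuran and the bulky silyloxy group is a poor ortho director, so deprotonation should occur at C2 only and the lithio species is trapped by the borate.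

Step 3
Reactants: 5 methyl 2,4,6-trihydroxybenzoate
Product: 6 methyl 2,6-dihydroxy-4-(trifluoromethylsulfonyloxy)benzoate
Conditions: PhNTf2 (1.0 equiv), Et3N, CH2Cl2, 0 °C → rt
Reagents that add atoms: N-phenylbis(trifluoromethanesulfonimide), O=S(=O)(N(c1ccccc1)S(=O)(=O)C(F)(F)F)C(F)(F)F
Why: Selective O-triflation of the non-chelated phenol; the 4-OH is para to the ester, not hydrogen-bonded to it and the most acidic, so one equivalent of the mild triflyl donor should sulfonylate it alone.

Step 4
Reactants: 6 methyl 2,6-dihydroxy-4-(trifluoromethylsulfonyloxy)benzoate; 4 4,4,5,5-tetramethyl-2-[6-(triisopropylsilyloxy)benzofuran-2-yl]-1,3,2-dioxaborolane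
Product: 7 methyl 2,6-dihydroxy-4-[6-(triisopropylsilyloxy)benzofuran-2-yl]benzoate
Conditions: XPhos Pd G3 (cat.), K3PO4, THF/H2O, 40 °C
Reagents that add atoms: none
Why: Suzuki–Miyaura coupling; the triflate para to the ester should add to Pd(0) readily, and the fast-activating biarylphosphine palladacycle lets transmetalation of the 2-benzofuranyl boronate outrun its protodeboronation at 40 °C, while free phenols and the TIPS ether tolerate aqueous phosphate.

Step 5
Reactants: 7 methyl 2,6-dihydroxy-4-[6-(triisopropylsilyloxy)benzofuran-2-yl]benzoate; 8 3-chloro-3-methylbut-1-yne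
Product: 9 methyl 2-hydroxy-6-(2-methylbut-3-yn-2-yloxy)-4-[6-(triisopropylsilyloxy)benzofuran-2-yl]benzoate
Conditions: 8 (1.05 equiv), DBU (1.1 equiv), CuCl2·2H2O (cat.), MeCN, −5 → 0 °C
Reagents that add atoms: 3-chloro-3-methylbut-1-yne (8), CC(C)(Cl)C#C
Why: Copper-catalysed propargylic etherification (attack of the phenoxide on a copper acetylide/allenylidene at the tertiary carbon); the two phenols are equivalent and the diol is more acidic than its mono-ether, so with one equivalent of base and electrophile the mono-ether should predominate.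

Step 6
Reactants: 9 methyl 2-hydroxy-6-(2-methylbut-3-yn-2-yloxy)-4-[6-(triisopropylsilyloxy)benzofuran-2-yl]benzoate
Product: 10 methyl 2-hydroxy-6-(2-methylbut-3-en-2-yloxy)-4-[6-(triisopropylsilyloxy)benzofuran-2-yl]benzoate
Conditions: H2 (1 atm), Lindlar catalyst, quinoline, EtOAc, rt
Reagents that add atoms: none
Why: Lindlar semihydrogenation; the poisoned catalyst should stop at the terminal alkene and leave the benzofuran, the aryl ethers and the ester untouched.

Step 7
Reactants: 10 methyl 2-hydroxy-6-(2-methylbut-3-en-2-yloxy)-4-[6-(triisopropylsilyloxy)benzofuran-2-yl]benzoate; 8 3-chloro-3-methylbut-1-yne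
Product: 11 methyl 2-(2-methylbut-3-en-2-yloxy)-6-(2-methylbut-3-yn-2-yloxy)-4-[6-(triisopropylsilyloxy)benzofuran-2-yl]benzoate
Conditions: 8 (3 equiv), DBU (3 equiv), CuCl2·2H2O (cat.), MeCN, 0 °C → rt
Reagents that add atoms: 3-chloro-3-methylbut-1-yne (8), CC(C)(Cl)C#C
Why: The same copper-catalysed propargylic etherification, now with excess reagents because the remaining phenol is hydrogen-bonded to the ester; at or below room temperature the tertiary allyl ether should not yet rearrange.

Step 8
Reactants: 11 methyl 2-(2-methylbut-3-en-2-yloxy)-6-(2-methylbut-3-yn-2-yloxy)-4-[6-(triisopropylsilyloxy)benzofuran-2-yl]benzoate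
Product: 15 methyl 7-hydroxy-2,2-dimethyl-6-(3-methylbut-2-enyl)-5-[6-(triisopropylsilyloxy)benzofuran-2-yl]-2H-chromene-8-carboxylate, via methyl 2-hydroxy-3-(3-methylbut-2-enyl)-6-(2-methylbut-3-yn-2-yloxy)-4-[6-(triisopropylsilyloxy)benzofuran-2-yl]benzoate 12 (not isolated), via methyl 2,6-dihydroxy-3-(3-methylbuta-1,2-dienyl)-5-(3-methylbut-2-enyl)-4-[6-(triisopropylsilyloxy)benzofuran-2-yl]benzoate 13 (not isolated), via methyl (5Z)-2-hydroxy-5-(3-methylbut-2-enylidene)-3-(3-methylbut-2-enyl)-6-oxo-4-[6-(triisopropylsilyloxy)benzofuran-2-yl]cyclohexa-1,3-diene-1-carboxylate 14 (not isolated)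
Conditions: PhNEt2 (degassed), 130 °C, then 185 °C, Ar
Reagents that add atoms: none
Why: At 130 °C the 1,1-dimethylallyl ether should undergo a chair-like aromatic Claisen [3,3] shift to the free ortho carbon and the dienone enolises to prenylphenol 12; at 185 °C the 1,1-dimethylpropargyl ether should undergo the propargyl Claisen [3,3] shift to the other free ortho carbon, the allenyl dienone enolises to 13, a [1,5]-H shift from the phenol gives o-quinone methide 14, and this cyclises. The closest known reactions are the thermal rearrangement of aryl 1,1-dimethylallyl ethers to o-prenylphenols and of aryl 1,1-dimethylpropargyl ethers to 2,2-dimethyl-2H-chromenes. The pyran ring is closed by a thermal oxa-6π electrocyclisation of 14 that forms O1–C2, after C4a–C4 has been made in the [3,3] shift. No stereocentre is formed, and the Z geometry of the exocyclic alkene of 14 that the closure needs follows from the cyclic hydrogen transfer. The selectivity needed is regiochemical: each shift must end on the C–H carbon next to the benzofuranyl group, and the ester on the carbon between the two oxygens secures this, because a shift to that carbon gives a dienone that cannot enolise and can only revert. The staged temperature lets the lower-barrier allyl shift finish first, and the basic solvent buffers traces of acid that would ionise the tertiary ethers or cyclise the o-prenylphenol.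

Step 9
Reactants: 15 methyl 7-hydroxy-2,2-dimethyl-6-(3-methylbut-2-enyl)-5-[6-(triisopropylsilyloxy)benzofuran-2-yl]-2H-chromene-8-carboxylate
Product: 18 cathafuran C, 5-(6-hydroxybenzofuran-2-yl)-2,2-dimethyl-6-(3-methylbut-2-enyl)-2H-chromen-7-ol, via methyl 7-hydroxy-5-(6-hydroxybenzofuran-2-yl)-2,2-dimethyl-6-(3-methylbut-2-enyl)-2H-chromene-8-carboxylate 16 (not isolated), via 7-hydroxy-5-(6-hydroxybenzofuran-2-yl)-2,2-dimethyl-6-(3-methylbut-2-enyl)-2H-chromene-8-carboxylic acid 17 (not isolated)
Conditions: KOH, EtOH/H2O (degassed), 85 °C, Ar; then AcOH to pH 5, 85 °C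
Reagents that add atoms: none
Why: Hot alkali should cleave the aryl silyl ether and saponify the ester, and the resulting 2-hydroxy-6-alkoxybenzoic acid, activated by two ortho oxygens, should lose CO2 by ipso-protonation on mild acidification and warming (saponification–protodecarboxylation of a resorcylate ester); only weak acid is used, so the o-prenylphenol and the chromene should not cyclise or hydrate.

Compound list
1 | benzofuran-6-ol | Oc1ccc2ccoc2c1 | starting material
2 | 6-(triisopropylsilyloxy)benzofuran | CC(C)[Si](Oc1ccc2ccoc2c1)(C(C)C)C(C)C | intermediate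
3 | [6-(triisopropylsilyloxy)benzofuran-2-yl]lithium | [Li]c1cc2ccc(O[Si](C(C)C)(C(C)C)C(C)C)cc2o1 | intermediate (not isolated)
4 | 4,4,5,5-tetramethyl-2-[6-(triisopropylsilyloxy)benzofuran-2-yl]-1,3,2-dioxaborolane | CC(C)[Si](Oc1ccc2cc(B3OC(C)(C)C(C)(C)O3)oc2c1)(C(C)C)C(C)C | intermediate
5 | methyl 2,4,6-trihydroxybenzoate | COC(=O)c1c(O)cc(O)cc1O | starting material
6 | methyl 2,6-dihydroxy-4-(trifluoromethylsulfonyloxy)benzoate | COC(=O)c1c(O)cc(OS(=O)(=O)C(F)(F)F)cc1O | intermediate
7 | methyl 2,6-dihydroxy-4-[6-(triisopropylsilyloxy)benzofuran-2-yl]benzoate | COC(=O)c1c(O)cc(-c2cc3ccc(O[Si](C(C)C)(C(C)C)C(C)C)cc3o2)cc1O | intermediate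
8 | 3-chloro-3-methylbut-1-yne | CC(C)(Cl)C#C | starting material
9 | methyl 2-hydroxy-6-(2-methylbut-3-yn-2-yloxy)-4-[6-(triisopropylsilyloxy)benzofuran-2-yl]benzoate | COC(=O)c1c(O)cc(-c2cc3ccc(O[Si](C(C)C)(C(C)C)C(C)C)cc3o2)cc1OC(C)(C)C#C | intermediate
10 | methyl 2-hydroxy-6-(2-methylbut-3-en-2-yloxy)-4-[6-(triisopropylsilyloxy)benzofuran-2-yl]benzoate | COC(=O)c1c(O)cc(-c2cc3ccc(O[Si](C(C)C)(C(C)C)C(C)C)cc3o2)cc1OC(C)(C)C=C | intermediate
11 | methyl 2-(2-methylbut-3-en-2-yloxy)-6-(2-methylbut-3-yn-2-yloxy)-4-[6-(triisopropylsilyloxy)benzofuran-2-yl]benzoate | COC(=O)c1c(OC(C)(C)C=C)cc(-c2cc3ccc(O[Si](C(C)C)(C(C)C)C(C)C)cc3o2)cc1OC(C)(C)C#C | intermediate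
12 | methyl 2-hydroxy-3-(3-methylbut-2-enyl)-6-(2-methylbut-3-yn-2-yloxy)-4-[6-(triisopropylsilyloxy)benzofuran-2-yl]benzoate | COC(=O)c1c(O)c(CC=C(C)C)c(-c2cc3ccc(O[Si](C(C)C)(C(C)C)C(C)C)cc3o2)cc1OC(C)(C)C#C | intermediate (not isolated)
13 | methyl 2,6-dihydroxy-3-(3-methylbuta-1,2-dienyl)-5-(3-methylbut-2-enyl)-4-[6-(triisopropylsilyloxy)benzofuran-2-yl]benzoate | COC(=O)c1c(O)c(CC=C(C)C)c(-c2cc3ccc(O[Si](C(C)C)(C(C)C)C(C)C)cc3o2)c(C=C=C(C)C)c1O | intermediate (not isolated)
14 | methyl (5Z)-2-hydroxy-5-(3-methylbut-2-enylidene)-3-(3-methylbut-2-enyl)-6-oxo-4-[6-(triisopropylsilyloxy)benzofuran-2-yl]cyclohexa-1,3-diene-1-carboxylate (o-quinone methide) | COC(=O)C1=C(O)C(CC=C(C)C)=C(c2cc3ccc(O[Si](C(C)C)(C(C)C)C(C)C)cc3o2)/C(=C/C=C(C)C)C1=O | intermediate (not isolated)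
15 | methyl 7-hydroxy-2,2-dimethyl-6-(3-methylbut-2-enyl)-5-[6-(triisopropylsilyloxy)benzofuran-2-yl]-2H-chromene-8-carboxylate | COC(=O)c1c(O)c(CC=C(C)C)c(-c2cc3ccc(O[Si](C(C)C)(C(C)C)C(C)C)cc3o2)c2C=CC(C)(C)Oc12 | intermediate
16 | methyl 7-hydroxy-5-(6-hydroxybenzofuran-2-yl)-2,2-dimethyl-6-(3-methylbut-2-enyl)-2H-chromene-8-carboxylate | COC(=O)c1c(O)c(CC=C(C)C)c(-c2cc3ccc(O)cc3o2)c2C=CC(C)(C)Oc12 | intermediate (not isolated)
17 | 7-hydroxy-5-(6-hydroxybenzofuran-2-yl)-2,2-dimethyl-6-(3-methylbut-2-enyl)-2H-chromene-8-carboxylic acid | OC(=O)c1c(O)c(CC=C(C)C)c(-c2cc3ccc(O)cc3o2)c2C=CC(C)(C)Oc12 | intermediate (not isolated)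
18 | cathafuran C, 5-(6-hydroxybenzofuran-2-yl)-2,2-dimethyl-6-(3-methylbut-2-enyl)-2H-chromen-7-ol | CC(C)=CCc1c(O)cc2c(c1-c1cc3ccc(O)cc3o1)C=CC(C)(C)O2 | target

Total step count: 9. Longest linear sequence: 8 steps (1, 2, 4, 5, 6, 7, 8, 9, from benzofuran-6-ol).

Steps most likely to fail

Step 8. The tertiary allyl ether may ionise or lose isoprene instead of rearranging, or the first-formed prenylphenol may degrade during the hotter propargyl stage, so that the two rearrangements do not both run to completion in one flask. The fallback sets out from 9 and runs the two rearrangements separately, the hot one first. Heating 9 in PhNEt2 at 185 °C should give, by propargyl Claisen shift, hydrogen shift and oxa-6π closure, methyl 7-hydroxy-2,2-dimethyl-5-[6-(triisopropylsilyloxy)benzofuran-2-yl]-2H-chromene-8-carboxylate F1. Copper-catalysed etherification of its phenol with 8 (DBU, CuCl2·2H2O, MeCN) should give methyl 2,2-dimethyl-7-(2-methylbut-3-yn-2-yloxy)-5-[6-(triisopropylsilyloxy)benzofuran-2-yl]-2H-chromene-8-carboxylate F2. Lindlar semihydrogenation, which should spare the disubstituted chromene alkene, should give methyl 2,2-dimethyl-7-(2-methylbut-3-en-2-yloxy)-5-[6-(triisopropylsilyloxy)benzofuran-2-yl]-2H-chromene-8-carboxylate F3. Heating F3 in PhNEt2 at 120 °C should move the allyl group to C6, the only free ortho carbon, and the route is rejoined at 15.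

Step 7. O-Alkylation of the hydrogen-bonded phenoxide next to the ester may be slow, so that the copper-bound propargyl electrophile is lost to elimination or oligomerisation. The fallback sets out from 9 and keeps its alkyne; the allyl ether is installed instead by a Tsuji–Trost etherification, for which acidic phenols are good partners. Treating 9 with tert-butyl 2-methylbut-3-en-2-yl carbonate and Pd(PPh3)4 in THF at 0 °C should give the branched tertiary ether under kinetic control and rejoins the route directly at 11 (steps 6 and 7 are bypassed; no new compound, F0).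

Step 9. Hydrolysis at the carbonyl of the doubly ortho-substituted ester, further deactivated by the neighbouring phenoxide, may stall, and the electron-rich phenoxides may oxidise on long heating in alkali. The fallback sets out from 15 and attacks the methyl carbon instead of the shielded carbonyl. Lithium iodide in refluxing pyridine should demethylate the ester by SN2 to 7-hydroxy-2,2-dimethyl-6-(3-methylbut-2-enyl)-5-[6-(triisopropylsilyloxy)benzofuran-2-yl]-2H-chromene-8-carboxylic acid F4. This acid should lose CO2 on acidification with AcOH and warming to give 2,2-dimethyl-6-(3-methylbut-2-enyl)-5-[6-(triisopropylsilyloxy)benzofuran-2-yl]-2H-chromen-7-ol F5. TBAF buffered with AcOH in THF at 0 °C should then remove the silyl group and give 18.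

Further compounds
F1 | step 8 | methyl 7-hydroxy-2,2-dimethyl-5-[6-(triisopropylsilyloxy)benzofuran-2-yl]-2H-chromene-8-carboxylate | COC(=O)c1c(O)cc(-c2cc3ccc(O[Si](C(C)C)(C(C)C)C(C)C)cc3o2)c2C=CC(C)(C)Oc12
F2 | step 8 | methyl 2,2-dimethyl-7-(2-methylbut-3-yn-2-yloxy)-5-[6-(triisopropylsilyloxy)benzofuran-2-yl]-2H-chromene-8-carboxylate | COC(=O)c1c(OC(C)(C)C#C)cc(-c2cc3ccc(O[Si](C(C)C)(C(C)C)C(C)C)cc3o2)c2C=CC(C)(C)Oc12
F3 | step 8 | methyl 2,2-dimethyl-7-(2-methylbut-3-en-2-yloxy)-5-[6-(triisopropylsilyloxy)benzofuran-2-yl]-2H-chromene-8-carboxylate | COC(=O)c1c(OC(C)(C)C=C)cc(-c2cc3ccc(O[Si](C(C)C)(C(C)C)C(C)C)cc3o2)c2C=CC(C)(C)Oc12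
F0 | step 7 | none | none
F4 | step 9 | 7-hydroxy-2,2-dimethyl-6-(3-methylbut-2-enyl)-5-[6-(triisopropylsilyloxy)benzofuran-2-yl]-2H-chromene-8-carboxylic acid | OC(=O)c1c(O)c(CC=C(C)C)c(-c2cc3ccc(O[Si](C(C)C)(C(C)C)C(C)C)cc3o2)c2C=CC(C)(C)Oc12
F5 | step 9 | 2,2-dimethyl-6-(3-methylbut-2-enyl)-5-[6-(triisopropylsilyloxy)benzofuran-2-yl]-2H-chromen-7-ol | CC(C)=CCc1c(O)cc2c(c1-c1cc3ccc(O[Si](C(C)C)(C(C)C)C(C)C)cc3o1)C=CC(C)(C)O2
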